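All runs were generated by integration on assumed constants, and the scatter is random.

Decision: we leave the east flask alone until 12 h and change nothing before then.

in all of them: first end groups 0.10 M; gas 32 mM (held)
- east: temperature 0 °C; the very flask that is asked about, followed so far
- north-east: temperature −15 °C; run made earlier
- flask: temperature 0 °C; time 12 h

| run | time / min | links / % | first end groups / % |
|---|---|---|---|
| east | 90.0 | 11.1 | 0.5 |
| east | 180 | 10.7 | 0 |
| east | 300 | 10.8 | 0 |
| east | 360 | 11.0 | 0 |
| east | 480 | 10.7 | 0.7 |
| east | 600 | 10.5 | 0 |
| east | 720 | 10.9 | 0 |
| north-east | 180 | 5.4 | 9.6 |
| north-east | 360 | 4.4 | 1.1 |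
| north-east | 600 | 3.2 | 0.3 |
| north-east | 720 | 2.8 | 0.5 |
| north-east | 900 | 3.5 | 0.6 |
| north-east | 1200 | 4.0 | 0.5 |
| north-east | 1500 | 3.4 | 0 |

(scatter of a reading: 0.5 percentage points)
- percent here means first end groups units held: one homo dimer counts as two
- at the start none of second end groups is dissolved
- links that was removed still counts
- on the list of suspects stand: first end groups + second end groups -> rings; gas <-> second end groups; links <-> isomer of the product; 2 first end groups -> homo dimer; first end groups + second end groups -> links
- additions bring no volume worth counting
- epsilon: at 12 h raise the temperature by 25 K, then wait 4.0 h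
- eta: at 12 h take out 90% of the links then present, then wait 4.0 h
- delta: change nothing and wait 4.0 h more
- zeta: at 12 h add first end groups, 50.0% of the amount charged, then wait 4.0 h
* links, in percent of the first end groups first charged, at 12 h
* what to do for the largest gain in links; "none" if nothing gains more than 2 percentage points (epsilon / eta / delta / zeta / none)
* links present, with what was taken out counted in, in percent of the first end groups first charged, after epsilon
* links present, with what was taken out counted in, in percent of the first end groups first charged, after delta

1. First end groups are the limiting reagent of the east flask: held gas keeps renewing second end groups, while c(first end groups) is charged once. So links still standing flat can gain by waiting no more than the feed reserve, the first end groups still free, in percent of the charge.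
2. In the flask now: the readings from 180 min on give a feed reserve of 0.117%, and links at 10.8%, flat within the scatter. The remaining 89.1% stands in unread products.
3. At 12 h: we expect links at 10.8%, and after delta about 10.9%. The reserve is far less than the margin, so delta is useless.
4. What to change: zeta renews the feed reserve by 50.0% of the charge, more than the margin, but we put no number on its gain, since that dose starts at a lower c(first end groups) than the first charge. The late north-east plateau is lower, 3.43%, so links climb with warmth, and we choose epsilon.
5. The forecast gives 10.8%, epsilon, 18% after epsilon and 10.8% after delta: “the flask is settled and waiting gains nothing”.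

The east flask gives 10.9% at 12 h with 0% of first end groups free; delta gains 0 percentage points and ends at 10.9%, while epsilon gains 16 points and reaches 26.9%.

    first end groups + second end groups → rings, rate k1*[first end groups] as long as [second end groups] is above zero (k = 3.20 × 10⁻⁴ s⁻¹, Ea = 88.0 kJ mol⁻¹)
    gas ⇌ second end groups, rate k2*(csat - [second end groups]) (kL = 0.00320 s⁻¹)
    links ⇌ isomer of the product (K = 1.70, k = 0.00280 s⁻¹, Ea = 70.0 kJ mol⁻¹, ΔH = −79.0 kJ mol⁻¹)
    2 first end groups → homo dimer (k = 0.00460 M⁻¹ s⁻¹, Ea = 58.0 kJ mol⁻¹)
    first end groups + second end groups → links (k = 0.0170 M⁻¹ s⁻¹, Ea = 60.0 kJ mol⁻¹)
    (constants at 0 °C)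

The same flask run at −25 °C holds a feed reserve of 6.4% at 12 h, more than the margin, so the reserve does not bar waiting there, and its links stand at 3.81%.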